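**Retrosynthetic overview**
- The enone Cα=Cβ bond is cut by a Claisen–Schmidt disconnection. This gives the ring A methyl ketone (3,4-dihydroxyacetophenone with both phenols as MOM ethers; ring A is bought) and a ring B benzaldehyde.
- The plan rests on ring B. The oxygens at C2 and C4 flank the prenyl-bearing C3, and C1 carries carbon. This is the imprint of a hexanoate chain with ketones at C3 and C5 and an alkyl group on the C4 between them, so ring B is built from a chain and never substituted as an arene.
- The aldehyde goes back (redox, 2-O-methylation, 4-O-MOM) to methyl 2,4-dihydroxy-3-prenylbenzoate, an isomer of a 4-pyranone-3-carboxylate. Base opens the O1–C2 bond, and the 6-methyl carbon (future C5) bonds to the old C2 (future C6).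
- The pyranone comes from pentane-2,4-dione by prenylation at the central carbon, carbomethoxylation of one terminal methyl through the dianion, and insertion of one CH unit with Me2NCH(OMe)2.
- Order of rings: the pyranone ring (step 3, temporary), then the ring B carbocycle (step 4).

Key step: step 4

Assumption: the 1,3-dicarbonyl compounds 3, 6, 7, 9 and 10 are drawn as keto tautomers whose C–H stereocentres are labile and carry no descriptor. The push–pull C=C bonds of 7 and 9 are configurationally labile and drawn without geometry.

**Step 1**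
Reactants: 1 pentane-2,4-dione; 2 1-bromo-3-methylbut-2-ene
Product: 3 3-(3-methylbut-2-enyl)pentane-2,4-dione
Conditions: K2CO3 (1.2 equiv), 1 (1.2 equiv), acetone, reflux
Reagents that add atoms: none
Why: SN2 C-alkylation of the potassium enolate of a symmetrical 1,3-diketone by a soft allylic bromide puts the prenyl group on the central carbon, the only nucleophilic carbon present, and a slight excess of 1 holds back a second alkylation.

**Step 2**
Reactants: 3 3-(3-methylbut-2-enyl)pentane-2,4-dione; 4 dimethyl carbonate
Product: 6 methyl 4-(3-methylbut-2-enyl)-3,5-dioxohexanoate, via dilithium dienolate 5 (not isolated)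
Conditions: LiN(iPr)2 (commercial solution, 3.2 equiv), THF, −78 to 0 °C; 4 (1.1 equiv), −78 to 0 °C; cold 1 M HCl
Reagents that add atoms: none
Why: Claisen-type C-acylation of a 1,3-diketone dianion: after the central C–H the base removes a proton from one of the two equivalent methyl groups, only this more basic terminal carbanion of 5 attacks the carbonate, and the third equivalent of base takes up the acidic C2–H of the product so that 6 cannot quench 5.

**Step 3**
Reactants: 6 methyl 4-(3-methylbut-2-enyl)-3,5-dioxohexanoate
Product: 8 methyl 6-methyl-5-(3-methylbut-2-enyl)-4-oxo-4H-pyran-3-carboxylate, via enaminone 7 (not isolated)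
Conditions: Me2NCH(OMe)2 (1.1 equiv), toluene, rt; then AcOH, 60 °C
Reagents that add atoms: N,N-dimethylformamide dimethyl acetal, COC(OC)N(C)C
Why: Aminomethylenation of an active methylene followed by cyclocondensation: only C2 of 6 carries two protons between two carbonyl groups (C4 has one proton, the C6 methyl is far less acidic), and in 7 the enol oxygen of the C5 ketone displaces dimethylamine from the aminomethylene carbon by addition–elimination, which closes the 4-pyranone.

**Step 4**
Reactants: 8 methyl 6-methyl-5-(3-methylbut-2-enyl)-4-oxo-4H-pyran-3-carboxylate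
Product: 11 methyl 2,4-dihydroxy-3-(3-methylbut-2-enyl)benzoate, via methoxymethylene chain 9 (not isolated), via cyclohexenedione 10 (not isolated)
Conditions: NaOMe (5 equiv), dry MeOH (0.02 M), argon, 0 °C to reflux; AcOH, 0 °C
Reagents that add atoms: none
Why: Methoxide adds to C2 of 8, the only unsubstituted ring carbon and the β-position of both the C4 ketone and the C3 ester, and the C2–O1 bond breaks by retro-oxa-Michael cleavage, which lays open chain 9 as the enolate of its 3,5-diketone (O1 becomes the C5 ketone oxygen). Proton exchange through methanol supplies a small stationary amount of the terminal CH2 enolate of the methyl ketone, which attacks the methoxymethylene carbon in a 6-endo-trig closure (both alkene carbons end up in the new ring), methoxide leaves again (vinylic addition–elimination) to give 10, and two enolisations turn 10 into the arene, held as its phenoxide, so that 8 to 11 is a net isomerisation with ring B bond C5–C6 as the only new skeletal bond. The closest known reaction type is the base-induced recyclisation of 4-pyranones to resorcinols through their 1,3,5-tricarbonyl chains (2,6-dimethyl-4-pyranone to orcinol) and the kindred conversion of 2-methylpyrylium salts into phenols, where the α-methyl carbon likewise becomes a ring carbon. The step needs carbon closure at the methoxymethylene carbon to win over oxygen reclosure, over closure of the same enolate on the ester carbonyl (6-exo-trig Claisen mode) and over retro-Claisen loss of the acetyl or formyl unit: oxygen reclosure and lactonisation are reversible in NaOMe/MeOH while aromatisation is not, the methoxymethylene carbon is a doubly activated formyl equivalent and far more electrophilic than the push–pull ester, and excess base keeps the diketone as its enolate, which shields both ketones from methoxide. The prenyl group on the central carbon disfavours the extended, oxygen-chelated enolate by allylic strain against both flanking carbon substituents and so helps the chain to fold, high dilution holds back intermolecular Michael addition, and methoxide matched to the methyl ester makes ester exchange invisible. No stereocentre is formed and the trisubstituted alkene is inert to base.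

**Step 5**
Reactants: 11 methyl 2,4-dihydroxy-3-(3-methylbut-2-enyl)benzoate
Product: 12 methyl 2-hydroxy-4-(methoxymethoxy)-3-(3-methylbut-2-enyl)benzoate
Conditions: MOMCl (1.1 equiv), K2CO3 (1.5 equiv), acetone, 0 °C to rt
Reagents that add atoms: chloromethyl methyl ether (MOMCl), COCCl
Why: Williamson-type O-alkylation under weak base is selective for the 4-OH because the 2-OH is locked in a hydrogen bond to the ester carbonyl and is both less acidic and less nucleophilic.

**Step 6**
Reactants: 12 methyl 2-hydroxy-4-(methoxymethoxy)-3-(3-methylbut-2-enyl)benzoate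
Product: 13 methyl 2-methoxy-4-(methoxymethoxy)-3-(3-methylbut-2-enyl)benzoate
Conditions: MeI (3 equiv), K2CO3 (3 equiv), DMF, 40 °C
Reagents that add atoms: iodomethane, CI
Why: Williamson O-methylation of the only remaining acidic site, for which K2CO3 in a dipolar aprotic solvent breaks the chelate and the small electrophile reaches the phenoxide between ester and prenyl group.

**Step 7**
Reactants: 13 methyl 2-methoxy-4-(methoxymethoxy)-3-(3-methylbut-2-enyl)benzoate
Product: 14 [2-methoxy-4-(methoxymethoxy)-3-(3-methylbut-2-enyl)phenyl]methanol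
Conditions: iBu2AlH (2.5 equiv), CH2Cl2, −78 to 0 °C; aq. KNaC4H4O6
Reagents that add atoms: none
Why: Hydride reduction of the aryl ester through the aldehyde stage to the benzylic alcohol, under which the acetal, the aryl ethers and the unactivated trisubstituted alkene are inert at low temperature.

**Step 8**
Reactants: 14 [2-methoxy-4-(methoxymethoxy)-3-(3-methylbut-2-enyl)phenyl]methanol
Product: 15 2-methoxy-4-(methoxymethoxy)-3-(3-methylbut-2-enyl)benzaldehyde
Conditions: MnO2 (activated, 15 equiv), CH2Cl2, rt
Reagents that add atoms: none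
Why: Heterogeneous MnO2 oxidation is selective for benzylic alcohols, stops at the aldehyde and is neutral, so that the MOM ether and the prenyl alkene stay untouched.

**Step 9**
Reactants: 16 1-(3,4-dihydroxyphenyl)ethanone
Product: 17 1-[3,4-bis(methoxymethoxy)phenyl]ethanone
Conditions: MOMCl (2.6 equiv), K2CO3 (4 equiv), acetone, 0 °C to rt
Reagents that add atoms: chloromethyl methyl ether (MOMCl), COCCl
Why: Twofold Williamson-type O-alkylation of the catechol masks both acidic, oxidation-prone phenols before the strongly basic condensation, while the methyl ketone is not enolised by K2CO3 and stays unalkylated.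

**Step 10**
Reactants: 15 2-methoxy-4-(methoxymethoxy)-3-(3-methylbut-2-enyl)benzaldehyde; 17 1-[3,4-bis(methoxymethoxy)phenyl]ethanone
Product: 19 (E)-1-[3,4-bis(methoxymethoxy)phenyl]-3-[2-methoxy-4-(methoxymethoxy)-3-(3-methylbut-2-enyl)phenyl]prop-2-en-1-one, via aldol adduct 18 (not isolated)
Conditions: KOH (50% aq.), EtOH, rt, argon, dark
Reagents that add atoms: none
Why: Claisen–Schmidt condensation: 17 is the only enolisable partner and 15 the only aldehyde, the aldol adduct 18 loses water by an E1cB path, and the reversible sequence delivers the conjugated alkene as its more stable E isomer with aryl and aroyl groups trans (the carbinol centre of 18 is racemic and is erased).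

**Step 11**
Reactants: 19 (E)-1-[3,4-bis(methoxymethoxy)phenyl]-3-[2-methoxy-4-(methoxymethoxy)-3-(3-methylbut-2-enyl)phenyl]prop-2-en-1-one
Product: 20 licoagrochalcone C, (E)-1-(3,4-dihydroxyphenyl)-3-[4-hydroxy-2-methoxy-3-(3-methylbut-2-enyl)phenyl]prop-2-en-1-one
Conditions: HCl (cat., 0.5 M in MeOH), rt, argon, dark
Reagents that add atoms: none
Why: Acid-catalysed acetal exchange with methanol removes all three MOM groups as dimethoxymethane at an acidity and temperature too low to protonate the trisubstituted prenyl alkene, and the E-enone, already the stable isomer, is not affected.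

**Compound list**
1 | pentane-2,4-dione | CC(=O)CC(C)=O | starting material
2 | 1-bromo-3-methylbut-2-ene | CC(C)=CCBr | starting material
3 | 3-(3-methylbut-2-enyl)pentane-2,4-dione | CC(=O)C(CC=C(C)C)C(C)=O | intermediate
4 | dimethyl carbonate | COC(=O)OC | starting material
5 | dilithium 3-(3-methylbut-2-enyl)penta-1,3-diene-2,4-diolate (not isolated) | [Li+].[Li+].C=C([O-])C(CC=C(C)C)=C(C)[O-] | intermediate
6 | methyl 4-(3-methylbut-2-enyl)-3,5-dioxohexanoate | COC(=O)CC(=O)C(CC=C(C)C)C(C)=O | intermediate
7 | methyl 2-(dimethylaminomethylidene)-4-(3-methylbut-2-enyl)-3,5-dioxohexanoate (not isolated) | COC(=O)C(=CN(C)C)C(=O)C(CC=C(C)C)C(C)=O | intermediate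
8 | methyl 6-methyl-5-(3-methylbut-2-enyl)-4-oxo-4H-pyran-3-carboxylate | COC(=O)C1=COC(C)=C(CC=C(C)C)C1=O | intermediate
9 | methyl 2-(methoxymethylidene)-4-(3-methylbut-2-enyl)-3,5-dioxohexanoate, present as sodium enolate (not isolated) | COC=C(C(=O)OC)C(=O)C(CC=C(C)C)C(C)=O | intermediate
10 | methyl 5-(3-methylbut-2-enyl)-4,6-dioxocyclohex-1-ene-1-carboxylate (not isolated) | COC(=O)C1=CCC(=O)C(CC=C(C)C)C1=O | intermediate
11 | methyl 2,4-dihydroxy-3-(3-methylbut-2-enyl)benzoate | COC(=O)c1ccc(O)c(CC=C(C)C)c1O | intermediate
12 | methyl 2-hydroxy-4-(methoxymethoxy)-3-(3-methylbut-2-enyl)benzoate | COC(=O)c1ccc(OCOC)c(CC=C(C)C)c1O | intermediate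
13 | methyl 2-methoxy-4-(methoxymethoxy)-3-(3-methylbut-2-enyl)benzoate | COC(=O)c1ccc(OCOC)c(CC=C(C)C)c1OC | intermediate
14 | [2-methoxy-4-(methoxymethoxy)-3-(3-methylbut-2-enyl)phenyl]methanol | OCc1ccc(OCOC)c(CC=C(C)C)c1OC | intermediate
15 | 2-methoxy-4-(methoxymethoxy)-3-(3-methylbut-2-enyl)benzaldehyde | O=Cc1ccc(OCOC)c(CC=C(C)C)c1OC | intermediate
16 | 1-(3,4-dihydroxyphenyl)ethanone (3,4-dihydroxyacetophenone) | CC(=O)c1ccc(O)c(O)c1 | starting material
17 | 1-[3,4-bis(methoxymethoxy)phenyl]ethanone | CC(=O)c1ccc(OCOC)c(OCOC)c1 | intermediate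
18 | 1-[3,4-bis(methoxymethoxy)phenyl]-3-hydroxy-3-[2-methoxy-4-(methoxymethoxy)-3-(3-methylbut-2-enyl)phenyl]propan-1-one, racemic (not isolated) | COc1c(C(O)CC(=O)c2ccc(OCOC)c(OCOC)c2)ccc(OCOC)c1CC=C(C)C | intermediate
19 | (E)-1-[3,4-bis(methoxymethoxy)phenyl]-3-[2-methoxy-4-(methoxymethoxy)-3-(3-methylbut-2-enyl)phenyl]prop-2-en-1-one | COc1c(/C=C/C(=O)c2ccc(OCOC)c(OCOC)c2)ccc(OCOC)c1CC=C(C)C | intermediate
20 | licoagrochalcone C, (E)-1-(3,4-dihydroxyphenyl)-3-[4-hydroxy-2-methoxy-3-(3-methylbut-2-enyl)phenyl]prop-2-en-1-one | COc1c(/C=C/C(=O)c2ccc(O)c(O)c2)ccc(O)c1CC=C(C)C | target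

**Step count**
- Total step count: 11.
- Longest linear sequence: 10 (steps 1 to 8, 10 and 11, from pentane-2,4-dione).

**Steps most likely to fail**

**1. Step 4 (ring transformation).**
What may go wrong:
- The population of the terminal methyl enolate may be too low for carbon closure, so the opened chain only returns to the pyranone.
- Retro-Claisen loss of the acetyl or the formyl unit may erode the chain.
- The same enolate may close on the ester carbonyl.
- Intermolecular Michael addition may set in.

Fallback: ring B is bought as an arene and the prenyl group is placed by directed ortho-metalation. It sets out from bromide 2 and comes back to the route at aldehyde 15, replacing steps 1 to 8.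
- Resorcinol is treated with NaH and MOMCl in DMF to give 1,3-bis(methoxymethoxy)benzene F1.
- n-BuLi in THF at 0 °C removes the proton between the two acetal oxygens to give [2,6-bis(methoxymethoxy)phenyl]lithium F2, which is alkylated by 2 to 1,3-bis(methoxymethoxy)-2-(3-methylbut-2-enyl)benzene F3.
- A second acetal-directed ring lithiation (n-BuLi, TMEDA, THF, 0 °C) gives [2,4-bis(methoxymethoxy)-3-(3-methylbut-2-enyl)phenyl]lithium F4, which is formylated with DMF to 2,4-bis(methoxymethoxy)-3-(3-methylbut-2-enyl)benzaldehyde F5.
- The MOM group ortho to the formyl group is the more labile one because of the neighbouring carbonyl. It is cleaved selectively with dilute HCl in MeOH at 0 °C to give 2-hydroxy-4-(methoxymethoxy)-3-(3-methylbut-2-enyl)benzaldehyde F6.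
- MeI and K2CO3 in DMF then give 15.

**2. Step 2 (dianion carbomethoxylation).**
What may go wrong:
- Proton transfer from the acidic product may quench the dianion.
- The amide base may attack the carbonate.
- The keto ester may lactonise during work-up.

Fallback: the chain is assembled by forming bond C4–C5 instead of C1–C2. It sets out from bromide 2 and comes back at keto ester 6.
- Commercial methyl acetoacetate is deprotonated twice with LiN(iPr)2 (2.1 equiv, THF, 0 °C) to dilithium 1-methoxybuta-1,3-diene-1,3-diolate F7.
- F7 is alkylated by 2 at its terminal carbon only, giving methyl 7-methyl-3-oxooct-6-enoate F8.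
- A second double deprotonation gives dilithium 1-methoxy-7-methylocta-1,3,6-triene-1,3-diolate F9, whose C4 carbanion is acetylated with N-methoxy-N-methylacetamide.
- The tetrahedral lithium chelate lasts until the acid quench, so the acidic product 6 never meets unreacted dianion.

**3. Step 11 (global MOM removal).**
What may go wrong:
- The liberated 4-OH may add across the neighbouring prenyl alkene under acid (ring closure to a chroman).
- Methanol may add to the same alkene.

Fallback: the protecting-group plan is changed to allyl ethers, which are removed without acid. It sets out from resorcylate 11 and ketone 16 and comes back at target 20.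
- Allyl bromide (1.1 equiv) and K2CO3 in acetone convert 11 into methyl 2-hydroxy-3-(3-methylbut-2-enyl)-4-(prop-2-enyloxy)benzoate F10.
- MeI and K2CO3 in DMF give methyl 2-methoxy-3-(3-methylbut-2-enyl)-4-(prop-2-enyloxy)benzoate F11.
- iBu2AlH gives [2-methoxy-3-(3-methylbut-2-enyl)-4-(prop-2-enyloxy)phenyl]methanol F12, and MnO2 gives 2-methoxy-3-(3-methylbut-2-enyl)-4-(prop-2-enyloxy)benzaldehyde F13.
- Ketone 16 with allyl bromide and K2CO3 gives 1-[3,4-bis(prop-2-enyloxy)phenyl]ethanone F14.
- KOH in EtOH joins F13 and F14 through the racemic aldol adduct 1-[3,4-bis(prop-2-enyloxy)phenyl]-3-hydroxy-3-[2-methoxy-3-(3-methylbut-2-enyl)-4-(prop-2-enyloxy)phenyl]propan-1-one F15. This dehydrates to (E)-1-[3,4-bis(prop-2-enyloxy)phenyl]-3-[2-methoxy-3-(3-methylbut-2-enyl)-4-(prop-2-enyloxy)phenyl]prop-2-en-1-one F16.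
- Tsuji–Trost-type deallylation with the zerovalent palladium catalyst Pd(PPh3)4 and K2CO3 in MeOH under argon releases 20. The C-bound prenyl group carries no leaving group and is not ionised.

**Further compounds**
F1 | step 4 | 1,3-bis(methoxymethoxy)benzene | COCOc1cccc(OCOC)c1
F2 | step 4 | [2,6-bis(methoxymethoxy)phenyl]lithium | [Li]c1c(OCOC)cccc1OCOC
F3 | step 4 | 1,3-bis(methoxymethoxy)-2-(3-methylbut-2-enyl)benzene | COCOc1cccc(OCOC)c1CC=C(C)C
F4 | step 4 | [2,4-bis(methoxymethoxy)-3-(3-methylbut-2-enyl)phenyl]lithium | [Li]c1ccc(OCOC)c(CC=C(C)C)c1OCOC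
F5 | step 4 | 2,4-bis(methoxymethoxy)-3-(3-methylbut-2-enyl)benzaldehyde | O=Cc1ccc(OCOC)c(CC=C(C)C)c1OCOC
F6 | step 4 | 2-hydroxy-4-(methoxymethoxy)-3-(3-methylbut-2-enyl)benzaldehyde | O=Cc1ccc(OCOC)c(CC=C(C)C)c1O
F7 | step 2 | dilithium 1-methoxybuta-1,3-diene-1,3-diolate | [Li+].[Li+].C=C([O-])C=C([O-])OC
F8 | step 2 | methyl 7-methyl-3-oxooct-6-enoate | COC(=O)CC(=O)CCC=C(C)C
F9 | step 2 | dilithium 1-methoxy-7-methylocta-1,3,6-triene-1,3-diolate | [Li+].[Li+].COC([O-])=CC([O-])=CCC=C(C)C
F10 | step 11 | methyl 2-hydroxy-3-(3-methylbut-2-enyl)-4-(prop-2-enyloxy)benzoate | COC(=O)c1ccc(OCC=C)c(CC=C(C)C)c1O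
F11 | step 11 | methyl 2-methoxy-3-(3-methylbut-2-enyl)-4-(prop-2-enyloxy)benzoate | COC(=O)c1ccc(OCC=C)c(CC=C(C)C)c1OC
F12 | step 11 | [2-methoxy-3-(3-methylbut-2-enyl)-4-(prop-2-enyloxy)phenyl]methanol | OCc1ccc(OCC=C)c(CC=C(C)C)c1OC
F13 | step 11 | 2-methoxy-3-(3-methylbut-2-enyl)-4-(prop-2-enyloxy)benzaldehyde | O=Cc1ccc(OCC=C)c(CC=C(C)C)c1OC
F14 | step 11 | 1-[3,4-bis(prop-2-enyloxy)phenyl]ethanone | CC(=O)c1ccc(OCC=C)c(OCC=C)c1
F15 | step 11 | 1-[3,4-bis(prop-2-enyloxy)phenyl]-3-hydroxy-3-[2-methoxy-3-(3-methylbut-2-enyl)-4-(prop-2-enyloxy)phenyl]propan-1-one, racemic | COc1c(C(O)CC(=O)c2ccc(OCC=C)c(OCC=C)c2)ccc(OCC=C)c1CC=C(C)C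
F16 | step 11 | (E)-1-[3,4-bis(prop-2-enyloxy)phenyl]-3-[2-methoxy-3-(3-methylbut-2-enyl)-4-(prop-2-enyloxy)phenyl]prop-2-en-1-one | COc1c(/C=C/C(=O)c2ccc(OCC=C)c(OCC=C)c2)ccc(OCC=C)c1CC=C(C)C
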